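Amounts are what I counted: product in moles per litre divided by the precatalyst charged, which gives turnovers and lets flasks with different charges of starting material be set side by side.

| setting | south-west | east | autumn | spring |
|---|---|---|---|---|
| starting material | 0.50 M | 0.50 M | 0.50 M | 1.0 M |
| solid reagent | 0.75 M | 0.75 M | 0.750 M | 1.50 M |
| precatalyst | 1.7 mM | 5 mM | 2.5 mM | 2.5 mM |
| remark | run made earlier | run made earlier |  |  |
| time |  |  | 4.0 h | 12 h |

- south-west (time / h: product / %, starting material / %): 0.133: 0.1, 100.1; 0.333: 0.1, 99.4; 0.667: 0, 98.7; 1.00: 1.3, 99.0; 1.33: 1.3, 98.7; 2.00: 3.6, 95.9; 2.50: 6.7, 92.5
- east (time / h: product / %, starting material / %): 0.200: 0.2, 100.4; 0.333: 0, 100.1; 0.417: 1.1, 100.2; 0.667: 1.1, 99.1; 1.00: 2.3, 97.6; 1.50: 5.6, 95.0; 2.50: 16.3, 83.3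

(each reading ± 0.5 percentage points)

- as a solid, counted per litre of solution: solid reagent
- at the start none of the solid reagent is in solution

1. which one finishes higher in amount of product, in percent of the starting material charged ("neither" within 2 percentage points) (autumn / spring / neither)
2. amount of product at the end, in percent of the starting material charged, autumn
3. amount of product at the end, in percent of the starting material charged, spring

I built the flask up from the east run, whose last reading stands higher above the scatter than the south-west one. That reading is 16.3 turnovers in 2.50 h.

First I took the main step alone, catalyst turning over steadily. A straight line then gives autumn 13.0%. But the east readings bend upward after an induction period, so I added a supply growing in step with time. That makes a parabola, turnovers equal to (t/τ) squared, with τ = 0.619 h, the turnover time. It returns 5.87% for the east run at 1.50 h, against 5.6% read. The south-west run is less kind: 5.54% against 6.7%.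

The parabola gives autumn 20.9% and spring 93.9%, with spring's doubled charge in the denominator. That is one end. The readings end at 2.50 h, so for the other end I let the supply stop there, with product running straight on at the parabola's slope at that point. This gives autumn 17.9% and spring 35.0%. Joining the ends by their mean, I committed to 19.4% for autumn and 64.5% for spring.

The forecast named spring as higher, with 21% for autumn and 80% for spring, on the ground of “something building up roughly linearly with time”.

The flask gave spring as higher, with 24.1% for autumn, above both my ends, and 61.1% for spring, between them.

    starting material + catalyst intermediate A → catalyst intermediate B (k = 7690 M⁻¹ h⁻¹)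
    coupling partner + free catalyst ⇌ catalyst intermediate A (K = 1.97 M⁻¹, k = 288 M⁻¹ h⁻¹)
    catalyst intermediate B → free catalyst + product (k = 324 h⁻¹)
    solid reagent ⇌ coupling partner, rate k4*(cs4 - [coupling partner]) while solid is left; crystals form when [coupling partner] > cs4 (solubility = 0.410 M, k = 0.238 h⁻¹)
    precatalyst ⇌ free catalyst (K = 1.70, k = 0.327 h⁻¹)

Spring finished higher mainly because of its longer time: with the time cut to autumn's, spring gave 12.3%. The parabola reaches spring's result at 9.68 h, yet spring took 12 h. Part of the reason is the low solubility of coupling partner, acting together with the length of the run: with that limit removed, spring gives 100%, and ten times as long gives 100%. In spring, [coupling partner] stood at 0.160 M after 6.00 h and 0.154 M after 12.0 h, so it did not grow between those times.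

The neighbouring flask is autumn read at 1.5 h, inside the readings' span, where the parabola gives 2.93%. The computed result there is 2.88%.

The readings were computed with made-up constants, noise included.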